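## Structural features

The target 20 contains a single ring, a benzene ring (C1–C6) that carries a methoxy group at C2, a methyl group at C4 and a free hydroxyl at C5, so the two oxygen substituents are para to each other and the ring is as electron-rich as a hydroquinone monoether. C1 is bonded to the only stereocentre, the fully substituted carbinol carbon C8, which holds the tertiary hydroxyl O8–H and two CH2O arms: C9, esterified with (E)-2-methylbut-2-enoic (tiglic) acid, and C10, esterified with acetic acid. Since both arms are acyloxymethyl groups, C8 is stereogenic only because the two acyl groups differ; with the ranking O8 > C9 > C10 > C1 the configuration is R. There is no neighbouring stereocentre to lean on, and the fragile points all concern this one centre: an acyl shift among O8, O9 and O10 moves an ester to the other arm and erodes the configuration, the tertiary benzylic C8–O8 bond next to an ortho-methoxy ring can ionise in strong acid, the conjugated alkene of the tiglate forbids late hydrogenolysis, and the phenol must be masked against acylation and oxidation. The real difficulty is therefore to build a quaternary oxygenated carbon whose two almost identical arms are distinguishable from the moment it is formed and stay so to the last step. The key step exploits that O8, C8, C1 and C9 form an α-hydroxy arylacetic (mandelic) acid when C9 is raised to the carboxyl level: C8 then bears an acidic hydrogen, its enolate is conjugated with ring C1–C6, and C10 can be attached as a one-carbon electrophile while C9 is still a carbonyl carbon.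

## Logic of the disconnections

20 from 19. The O–Si bond at the C5 oxygen is cut last. The phenol has to be masked from the first step on, because free it would steer bromination to the wrong ring position and compete in both acylations; a bulky silyl ether is chosen because it comes off without base, strong acid or hydrogen. The gain is an end game free of chemoselectivity problems. The forward step must release the phenol under buffered conditions so that no alkoxide forms at O8.

19 from 18. The O10–acetyl bond is cut. Acetate is the more mobile of the two acyl groups, so it is attached last, when O10–H is the only primary hydroxyl left. The forward step must be a fast, primary-selective acetylation that leaves the tertiary O8–H alone and gives the ester already present in 18 no time to shift.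

18 from 17. The O10–Si bond is cut. This exposes the second arm only after the first is esterified. The demand is cleavage of an alkyl silyl ether beside an aryl silyl ether, which calls for mild acid, not fluoride or base.

17 from 15 and 16. The O9–acyl bond is cut. The hindered, conjugated acyl group of 16 is the slower one to migrate, and 15 has only one primary hydroxyl free, so no selection between arms is needed. The forward step must prefer the primary over the tertiary hydroxyl and keep the E alkene.

15 from 14. The two C9–H bonds are removed and O8 and C9 are tied back into the lactone acetal. This makes C9 and C10 different in kind (a carbonyl carbon against a silyloxymethyl group) and not merely in their esters. The demand is a hydride reduction that opens the lactone acetal completely and does not let the silyl group on O10 move to O9.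

14 from 13. The O10–Si bond is cut. Protection must precede reduction, because reduction of 13 itself would give a 2-arylglycerol with two identical arms and no stereocentre.

13 from 10 and 11 (through 12). The C8–C10 bond is cut; this is the strategic disconnection. It removes the quaternary centre and leaves a mandelic acid derivative with one easily set secondary stereocentre plus a one-carbon electrophile. The demand is that 12 be attacked by 11 on one face only, which requires 10 to be the pure cis diastereomer.

10 from 8 and 9. The two C–O bonds to the acetal carbon are cut. The acetal copies the configuration of C8 onto a second centre that survives enolisation. The demand is cis selectivity in ring formation and a purification that removes the trans isomer.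

8 from 7, and 7 from 6. The O–ethyl ester linkage (hydrolysis) and the C8–H bond (reduction) are cut. This traces the stereocentre to a prochiral ketone that a catalytic asymmetric hydrogen transfer can reduce. The demands are high enantioselectivity and an ester cleavage that neither epimerises C8 nor strips the aryl silyl ether.

6 from 3 and 4 (through 5). The C1–C8 bond is cut. An aryl nucleophile and 4 deliver C8 and C9 together, each at the right oxidation level, in one step. The demand is single addition to 4.

3 from 2, and 2 from 1. The C–Br bond and the O–Si bond at the phenol are cut, which leads to a purchasable phenol. The demand is bromination ortho to the methoxy and para to the methyl group; the bulky, weakly donating silyloxy group makes that the most reactive site.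

## Other disconnections considered

Alternative 1: The cut is the C10–O bond of the acetate, with C10 and O8 folded back into an oxirane. Forward, acetate (CsOAc buffered with acetic acid) would attack the CH2 carbon of the epoxy tiglate A2 and give A1, the triisopropylsilyl ether of the target, which is the same compound as 19. A2 would come from the 2-arylallyl alcohol A3 (from 3 by cross-coupling) by Katsuki–Sharpless epoxidation and tigloylation.
- In its favour: opening at the unsubstituted carbon leaves the C8–O8 bond alone, so the configuration of A2 would be carried over. Both esters arrive on their arms without a free primary mono-ester such as 18 ever existing, a point on which this plan is the better one. The route would be roughly half as long, so it is also better on step economy.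
- Against it here: C8 of A2 is a tertiary, benzylic epoxide carbon on a ring with an ortho methoxy and a para methyl group. Acid-assisted C–O ionisation would compete with SN2 attack at CH2, leading to attack at C8, to a 1,2-hydride shift to an aldehyde, or to participation by the tiglate carbonyl with scrambling of the acyl groups. The enantiomeric purity would rest on epoxidation of a 1,1-disubstituted allylic alcohol, whose epoxy alcohol is readily opened by titanium alkoxide, with no crystalline relay to upgrade it.
- Comparison: the two plans meet at the same late compound and finish it identically. The chosen plan puts its stereochemical burden on a substrate-controlled C–C bond formation preceded by a purifiable diastereomer; this one puts it on a regiochemical contest at the most cation-stabilising carbon of the molecule, which is judged the weaker bet despite the shorter sequence.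

Alternative 2: The cut is the C8–O8 bond. The allylic phenyl sulfoxide A5 (2Z,4R; either configuration at sulfur) would undergo the Mislow–Evans [2,3] shift to a sulfenate, with oxygen delivered to C8 on the face from which sulfur departs and an E-propenyl group formed. P(OMe)3 would then cleave the S–O bond to give the tertiary allylic alcohol A4. The propenyl group of A4 is a masked C9; ozonolysis and reduction would bring the route to 15.
- In its favour: transfer of chirality from a secondary C–S centre to the quaternary C–O centre is suprafacial and stereospecific. The two arms are again created unlike (propenyl against silyloxymethyl), so on arm differentiation it is the equal of the chosen plan. The key step needs no strong base, no cryogenic enolate and no gaseous electrophile, which makes it operationally the easier one.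
- Against it here: in A5 the alkene is trisubstituted and conjugated with the aryl ring, and the rearrangement gives up that conjugation to build a hindered tertiary sulfenate, so the conversion would depend entirely on the thiophile. Faithful transfer requires A5 to be pure in both alkene geometry and C4 configuration, which costs several steps. Unmasking C9 means ozonolysis beside an electron-rich hydroquinone diether and handling of an α-hydroxy aldehyde.
- Comparison: it solves the same structural problem by a C–O instead of a C–C bond formation, and its mechanism is as well understood. It is clearly longer (extra steps between A4 and 15, and a longer way to A5 than to 10), so the chosen plan is preferred on step economy and on the robustness of its stereochemical relay.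

Alternative 3: The cut is the C1–C8 bond. The arylboronic acid A7 would add, under catalysis by a chiral monovalent rhodium complex (for example [RhCl(C2H4)2]2 with a chiral diene), to the ketone carbonyl of the silyloxy pyruvate A8. This would give the tertiary α-hydroxy ester A6, forming the aryl–carbon bond and the stereocentre together; LiBH4 reduction of A6 would give 15 directly.
- In its favour: it is convergent, and it creates C8 with C9 (ester) and C10 (silyl ether) already unlike, so on arm differentiation it equals the chosen plan. It is catalytic in the chiral source. It would reach 15 in about five steps along its longest line where the chosen plan needs nine, so it is the better plan on step economy.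
- Against it here: the catalyst would have to tell apart two ketone substituents of similar size (CO2Me and CH2OSi), a less favourable case than the aryl or alkyl ketoesters for which such additions are established. A7 is ortho-alkoxy substituted and electron-rich, so transmetalation would be slowed while protodeboronation is easy. A8 is enolisable and can lose its silyloxy group by β-elimination under the basic conditions of the addition. There is no diastereomer to crystallise if selectivity falls short.
- Comparison: this plan relies on catalyst control with an uncertain substrate fit; the chosen plan relies on substrate control by a purifiable acetal. The chosen plan is longer by about four steps, but every step belongs to a well-charted reaction class; this alternative is the way to shorten the route should the addition prove selective.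

Key step: step 7

## Remarks before the steps

- In the step names, Ar stands for 2-methoxy-4-methyl-5-(triisopropylsilyloxy)phenyl; full names are in the compound list.
- Assumption: the transfer hydrogenation of 6 follows the usual model in which the aryl group lies next to the η6-arene, so the (R,R) ligand should give the (S) alcohol; if the sense were opposite, the (S,S) complex would be used with no other change.
- Configuration check: the descriptors of the target (R at C8), of the cis acetal 10 (2S,5S) and of the aldol product 13 (2S,5R) were re-derived from the structures and agree with one another. The arrangement at C5 of 13 maps onto R at C8 of 20 when the lactone carbonyl becomes C9 and the new carbon C10. The descriptor then changes (R in 13 and 14, S in 15 and 17, R in 18 to 20) only because the ranking of the arms changes; no step after step 7 touches the centre.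
- Protecting-group design: the phenol is carried as its triisopropylsilyl ether from step 1 to step 13. Of the common silyl groups it is the most resistant to hydroxide, amide base and hydride, it is inert to the acid of steps 6 and 11, and buffered fluoride removes it without harming the tiglate. The tiglate is installed before the acetate because it migrates more slowly.

## Route

Step 1
Reactants: 1 4-methoxy-2-methylphenol
Product: 2 triisopropyl(4-methoxy-2-methylphenoxy)silane
Conditions: i-Pr3SiCl, imidazole, DMF, 25 °C
Reagents that add atoms: triisopropylsilyl chloride, CC(C)[Si](Cl)(C(C)C)C(C)C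
Why: Imidazole-promoted silylation of a phenol with a trialkylsilyl chloride; the bulky, weakly donating silyl ether should survive the later hydroxide, amide-base and hydride steps and shields its own ortho position in step 2.

Step 2
Reactants: 2 triisopropyl(4-methoxy-2-methylphenoxy)silane
Product: 3 (5-bromo-4-methoxy-2-methylphenoxy)triisopropylsilane
Conditions: NBS, MeCN, 0 °C to 25 °C, dark
Reagents that add atoms: N-bromosuccinimide, O=C1CCC(=O)N1Br
Why: Electrophilic aromatic bromination; the carbon ortho to OMe and para to CH3 is doubly activated and unhindered, whereas the site ortho to the bulky silyloxy group is only singly activated and the site between OMe and CH3 is crowded.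

Step 3
Reactants: 3 (5-bromo-4-methoxy-2-methylphenoxy)triisopropylsilane, 4 diethyl oxalate
Product: 6 ethyl 2-Ar-2-oxoacetate, via arylmagnesium bromide 5 (not isolated)
Conditions: Mg, I2 (cat.), THF, 50 °C; then added to 4 (2.5 equiv), THF, −78 °C; 1 M HCl
Reagents that add atoms: none
Why: Grignard formation followed by inverse addition to excess dialkyl oxalate, a standard aryl glyoxylate synthesis; the magnesium hemiketal alkoxide formed at −78 °C does not collapse before the quench, so a second addition should not occur.

Step 4
Reactants: 6 ethyl 2-Ar-2-oxoacetate
Product: 7 ethyl (2S)-2-hydroxy-2-Ar-acetate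
Conditions: RuCl[(R,R)-TsDPEN](p-cymene) (1 mol %), HCO2H/Et3N (5:2), DMF, 25 °C
Reagents that add atoms: none
Why: Noyori–Ikariya asymmetric transfer hydrogenation of an aryl α-keto ester by a divalent ruthenium hydride; in the six-membered outer-sphere transition state the aryl group sits next to the cymene ring, which with the (R,R) ligand should place hydride so that C8 becomes S.

Step 5
Reactants: 7 ethyl (2S)-2-hydroxy-2-Ar-acetate
Product: 8 (2S)-2-hydroxy-2-Ar-acetic acid
Conditions: LiOH·H2O, THF/H2O (3:1), 0 °C; then 1 M HCl to pH 3
Reagents that add atoms: lithium hydroxide, [Li+].[OH-]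
Why: Saponification of an unhindered ethyl ester at 0 °C should be much faster than hydroxide attack on the hindered aryl triisopropylsilyl ether (further shielded by the ortho methyl group), and the carboxylate formed protects C8–H from enolisation.

Step 6
Reactants: 8 (2S)-2-hydroxy-2-Ar-acetic acid, 9 pivalaldehyde
Product: 10 (2S,5S)-2-tert-butyl-5-Ar-1,3-dioxolan-4-one (cis)
Conditions: p-TsOH·H2O (cat.), pentane, reflux, Dean–Stark; crystallisation from pentane, −20 °C
Reagents that add atoms: none
Why: Acid-catalysed acetalisation of an α-hydroxy acid with azeotropic removal of water, the first stage of self-regeneration of stereocentres; under equilibration the cis 2,5-disubstituted ring should predominate and crystallisation should bring it to diastereomeric purity, so the configuration of C8 is copied onto the acetal carbon.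

Step 7
Reactants: 10 (2S,5S)-2-tert-butyl-5-Ar-1,3-dioxolan-4-one, 11 formaldehyde (monomeric)
Product: 13 (2S,5R)-2-tert-butyl-5-(hydroxymethyl)-5-Ar-1,3-dioxolan-4-one, via lithium enolate 12 (not isolated)
Conditions: LiN(iPr)2, THF, −78 °C; then CH2O gas (from (CH2O)n, 150 °C, N2 stream), −78 °C; AcOH, −78 °C
Reagents that add atoms: none
Why: LiN(iPr)2 removes the ring proton at C5 (the future C8), which is acidified by the lactone carbonyl and the aryl ring, to give the planar lithium enolate 12; at this point the original stereocentre is erased and only the acetal carbon remains stereogenic. The enolate adds to monomeric 11 in an aldol reaction that forms the C8–C10 bond and the quaternary centre; no ring is closed. The closest known reaction type is the alkylation and aldol addition of enolates of mandelic acid-derived cis-2-tert-butyl-1,3-dioxolan-4-ones. The new stereocentre is controlled by the acetal carbon C2: its tert-butyl group blocks one face of the nearly flat five-membered enolate, the electrophile enters anti to it, and the hydroxymethyl group takes the place of the former hydrogen, which amounts to overall retention and gives the 2S,5R product. The only selectivity needed is between the two enolate faces, since formaldehyde creates no second stereocentre; it is secured by the diastereomeric purity of 10 and by holding 12 at −78 °C, where fragmentation of the acetal is slow. Quenching cold with acetic acid should prevent retro-aldol loss of 11 from the lithium aldolate.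

Step 8
Reactants: 13 (2S,5R)-2-tert-butyl-5-(hydroxymethyl)-5-Ar-1,3-dioxolan-4-one
Product: 14 (2S,5R)-2-tert-butyl-5-[(tert-butyldimethylsilyloxy)methyl]-5-Ar-1,3-dioxolan-4-one
Conditions: t-BuMe2SiCl, imidazole, DMF, 0 °C to 25 °C
Reagents that add atoms: tert-butyldimethylsilyl chloride, CC(C)(C)[Si](C)(C)Cl
Why: Standard imidazole-promoted silylation of a primary alcohol; it must precede reduction, because reducing unprotected 13 would give an achiral 2-arylglycerol with identical arms.

Step 9
Reactants: 14 (2S,5R)-2-tert-butyl-5-[(tert-butyldimethylsilyloxy)methyl]-5-Ar-1,3-dioxolan-4-one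
Product: 15 (2S)-3-(tert-butyldimethylsilyloxy)-2-Ar-propane-1,2-diol
Conditions: LiAlH4, THF, 0 °C; EtOAc, then aq. KNaC4H4O6
Reagents that add atoms: none
Why: Hydride reduction of the lactone acetal: addition to the carbonyl opens the ring, the hemiacetal alkoxide expels pivalaldehyde (reduced in turn), and C9 is reduced to the primary alcohol, so the 1,2-diol is released in one operation; aluminium alkoxides at 0 °C should not promote silyl migration and the stereocentre is untouched.

Step 10
Reactants: 15 (2S)-3-(tert-butyldimethylsilyloxy)-2-Ar-propane-1,2-diol, 16 tigloyl chloride
Product: 17 (2S)-3-(tert-butyldimethylsilyloxy)-2-hydroxy-2-Ar-propyl (2E)-2-methylbut-2-enoate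
Conditions: pyridine, DMAP (0.1 equiv), CH2Cl2, 0 °C to 25 °C
Reagents that add atoms: none
Why: DMAP-catalysed acylation with an acid chloride selects the primary hydroxyl over the hindered tertiary benzylic one; with pyridine as the only base no vinylketene should form, so the E alkene of the tiglate is kept.

Step 11
Reactants: 17 (2S)-3-(tert-butyldimethylsilyloxy)-2-hydroxy-2-Ar-propyl (2E)-2-methylbut-2-enoate
Product: 18 (2R)-2,3-dihydroxy-2-Ar-propyl (2E)-2-methylbut-2-enoate
Conditions: (+)-camphor-10-sulfonic acid (0.1 equiv), MeOH/CH2Cl2 (1:1), 0 °C; pH 7 phosphate buffer
Reagents that add atoms: none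
Why: Acid-catalysed methanolysis cleaves a primary alkyl silyl ether much faster than an aryl triisopropylsilyl ether, whose oxygen is poorly basic; catalytic acid at 0 °C should not ionise the tertiary benzylic alcohol, which is deactivated by two β-oxygen substituents, and the hindered conjugated ester migrates only slowly under acid.

Step 12
Reactants: 18 (2R)-2,3-dihydroxy-2-Ar-propyl (2E)-2-methylbut-2-enoate
Product: 19 (2R)-3-acetoxy-2-hydroxy-2-Ar-propyl (2E)-2-methylbut-2-enoate
Conditions: Ac2O (1.3 equiv), pyridine, DMAP (0.05 equiv), CH2Cl2, 0 °C, used directly on crude 18
Reagents that add atoms: acetic anhydride, CC(=O)OC(C)=O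
Why: DMAP-catalysed acetylation of the primary alcohol is fast at 0 °C and should outrun both acylation of the tertiary hydroxyl and migration of the tiglate; once O10 is acetylated no primary hydroxyl remains and the two arms are locked.

Step 13
Reactants: 19 (2R)-3-acetoxy-2-hydroxy-2-Ar-propyl (2E)-2-methylbut-2-enoate
Product: 20 (2R)-3-acetoxy-2-hydroxy-2-(5-hydroxy-2-methoxy-4-methylphenyl)propyl (2E)-2-methylbut-2-enoate
Conditions: Bu4NF/AcOH (1:1), THF, 0 °C
Reagents that add atoms: none
Why: Fluoride cleaves aryl silyl ethers readily because phenoxide is a good leaving group; buffering with acetic acid protonates the phenoxide and prevents an O8 alkoxide, so neither ester should migrate and the tiglate is untouched.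

## Compound list

1 | 4-methoxy-2-methylphenol | COc1ccc(O)c(C)c1 | starting material
2 | triisopropyl(4-methoxy-2-methylphenoxy)silane | COc1ccc(O[Si](C(C)C)(C(C)C)C(C)C)c(C)c1 | intermediate
3 | (5-bromo-4-methoxy-2-methylphenoxy)triisopropylsilane | COc1cc(C)c(O[Si](C(C)C)(C(C)C)C(C)C)cc1Br | intermediate
4 | diethyl oxalate | CCOC(=O)C(=O)OCC | starting material
5 | [2-methoxy-4-methyl-5-(triisopropylsilyloxy)phenyl]magnesium bromide (formed in the flask, not isolated) | COc1cc(C)c(O[Si](C(C)C)(C(C)C)C(C)C)cc1[Mg]Br | intermediate
6 | ethyl 2-[2-methoxy-4-methyl-5-(triisopropylsilyloxy)phenyl]-2-oxoacetate | CCOC(=O)C(=O)c1cc(O[Si](C(C)C)(C(C)C)C(C)C)c(C)cc1OC | intermediate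
7 | ethyl (2S)-2-hydroxy-2-[2-methoxy-4-methyl-5-(triisopropylsilyloxy)phenyl]acetate | CCOC(=O)[C@@H](O)c1cc(O[Si](C(C)C)(C(C)C)C(C)C)c(C)cc1OC | intermediate
8 | (2S)-2-hydroxy-2-[2-methoxy-4-methyl-5-(triisopropylsilyloxy)phenyl]acetic acid | OC(=O)[C@@H](O)c1cc(O[Si](C(C)C)(C(C)C)C(C)C)c(C)cc1OC | intermediate
9 | pivalaldehyde (2,2-dimethylpropanal) | CC(C)(C)C=O | starting material
10 | (2S,5S)-2-tert-butyl-5-[2-methoxy-4-methyl-5-(triisopropylsilyloxy)phenyl]-1,3-dioxolan-4-one (cis) | CC(C)(C)[C@@H]1OC(=O)[C@H](c2cc(O[Si](C(C)C)(C(C)C)C(C)C)c(C)cc2OC)O1 | intermediate
11 | formaldehyde (monomer, from cracked paraformaldehyde) | C=O | starting material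
12 | lithium (2S)-2-tert-butyl-5-[2-methoxy-4-methyl-5-(triisopropylsilyloxy)phenyl]-1,3-dioxol-4-olate (lithium enolate, not isolated) | CC(C)(C)[C@@H]1OC(O[Li])=C(c2cc(O[Si](C(C)C)(C(C)C)C(C)C)c(C)cc2OC)O1 | intermediate
13 | (2S,5R)-2-tert-butyl-5-(hydroxymethyl)-5-[2-methoxy-4-methyl-5-(triisopropylsilyloxy)phenyl]-1,3-dioxolan-4-one | CC(C)(C)[C@@H]1OC(=O)[C@](CO)(c2cc(O[Si](C(C)C)(C(C)C)C(C)C)c(C)cc2OC)O1 | intermediate
14 | (2S,5R)-2-tert-butyl-5-[(tert-butyldimethylsilyloxy)methyl]-5-[2-methoxy-4-methyl-5-(triisopropylsilyloxy)phenyl]-1,3-dioxolan-4-one | CC(C)(C)[C@@H]1OC(=O)[C@](CO[Si](C)(C)C(C)(C)C)(c2cc(O[Si](C(C)C)(C(C)C)C(C)C)c(C)cc2OC)O1 | intermediate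
15 | (2S)-3-(tert-butyldimethylsilyloxy)-2-[2-methoxy-4-methyl-5-(triisopropylsilyloxy)phenyl]propane-1,2-diol | OC[C@](O)(CO[Si](C)(C)C(C)(C)C)c1cc(O[Si](C(C)C)(C(C)C)C(C)C)c(C)cc1OC | intermediate
16 | tigloyl chloride, (2E)-2-methylbut-2-enoyl chloride | C/C=C(\C)C(Cl)=O | starting material
17 | (2S)-3-(tert-butyldimethylsilyloxy)-2-hydroxy-2-[2-methoxy-4-methyl-5-(triisopropylsilyloxy)phenyl]propyl (2E)-2-methylbut-2-enoate | C/C=C(\C)C(=O)OC[C@](O)(CO[Si](C)(C)C(C)(C)C)c1cc(O[Si](C(C)C)(C(C)C)C(C)C)c(C)cc1OC | intermediate
18 | (2R)-2,3-dihydroxy-2-[2-methoxy-4-methyl-5-(triisopropylsilyloxy)phenyl]propyl (2E)-2-methylbut-2-enoate | C/C=C(\C)C(=O)OC[C@](O)(CO)c1cc(O[Si](C(C)C)(C(C)C)C(C)C)c(C)cc1OC | intermediate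
19 | (2R)-3-acetoxy-2-hydroxy-2-[2-methoxy-4-methyl-5-(triisopropylsilyloxy)phenyl]propyl (2E)-2-methylbut-2-enoate | C/C=C(\C)C(=O)OC[C@](O)(COC(C)=O)c1cc(O[Si](C(C)C)(C(C)C)C(C)C)c(C)cc1OC | intermediate
20 | (2R)-3-acetoxy-2-hydroxy-2-(5-hydroxy-2-methoxy-4-methylphenyl)propyl (2E)-2-methylbut-2-enoate | C/C=C(\C)C(=O)OC[C@](O)(COC(C)=O)c1cc(O)c(C)cc1OC | target

## Step count and least certain steps

Total: 13 steps. Longest linear sequence: 13 steps (1 to 20); compounds 4, 9, 11 and 16 are purchased and enter directly.

Step 7 (key step). The most likely failure is incomplete capture of enolate 12: monomeric 11 repolymerises on cold surfaces, so the enolate may be under-dosed and then fragment at the acetal or be reprotonated at the quench. Retro-aldol loss of 11 if the aldolate warms before quenching is the second possibility. Loss of facial selectivity is unlikely unless trans acetal is carried in. Fallback: starting from 10, 12 would be formed as before and alkylated with benzyl chloromethyl ether, an irreversible SN2 reaction with a liquid electrophile that makes the same C8–C10 bond on the same face. This would give (2S,5R)-5-[(benzyloxy)methyl]-2-tert-butyl-5-Ar-1,3-dioxolan-4-one F1; hydrogenolysis (H2, Pd/C, EtOAc; no alkene is present yet) would then rejoin the route at 13.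

Step 9. The concern is migration of the silyl group from O10 to the O9 or O8 alkoxide during reduction or work-up; this would interchange the two arms and lower the enantiomeric purity without changing the constitution. Partial loss of the aryl silyl ether is a lesser concern. Fallback: starting from 13, the hydroxyl would be protected as a mixed ketal, which cannot migrate under basic conditions. 2-Methoxypropene and catalytic pyridinium p-toluenesulfonate should give (2S,5R)-2-tert-butyl-5-{[(2-methoxypropan-2-yl)oxy]methyl}-5-Ar-1,3-dioxolan-4-one F2. LiAlH4 reduction would give (2S)-3-[(2-methoxypropan-2-yl)oxy]-2-Ar-propane-1,2-diol F3, and acylation with 16 as in step 10 would give (2R)-2-hydroxy-3-[(2-methoxypropan-2-yl)oxy]-2-Ar-propyl (2E)-2-methylbut-2-enoate F4. Brief methanolysis with pyridinium p-toluenesulfonate at 0 °C would rejoin the route at 18.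

Step 11 (with step 12). Two processes threaten this stage: cleavage of the aryl silyl ether along with the alkyl one, and acyl migration in the free mono-ester 18 (by the 1,3 path or through O8), which would erode the configuration. The second is countered by keeping 18 cold and acetylating it at once. Fallback for the first, which gives up silyl orthogonality altogether: starting from 17, both silyl groups would be removed with HF·pyridine in THF to give (2R)-2,3-dihydroxy-2-(5-hydroxy-2-methoxy-4-methylphenyl)propyl (2E)-2-methylbut-2-enoate F5. Acetylation of the primary alcohol and the phenol (Ac2O, pyridine, 0 °C) would give (2R)-3-acetoxy-2-(5-acetoxy-2-methoxy-4-methylphenyl)-2-hydroxypropyl (2E)-2-methylbut-2-enoate F6. The much more labile aryl acetate alone would then be cleaved by methanolysis promoted by NH4OAc in aqueous methanol, arriving at 20.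

Step 5. Hydroxide attack at silicon (loss of the aryl silyl ether) and base-mediated epimerisation at C8 are the likely failures. Fallback that avoids hydroxide: starting from 3, the Grignard reagent 5 would be acylated with dibenzyl oxalate to give benzyl 2-Ar-2-oxoacetate F7. The same transfer hydrogenation would give benzyl (2S)-2-hydroxy-2-Ar-acetate F8, and hydrogenolysis of the benzyl ester (H2, Pd/C, EtOAc) would rejoin the route at 8.

Step 6. An insufficient cis preference at equilibrium, or failure of the cis acetal to crystallise because of the lipophilic silyl group, would leave trans acetal in 10; in step 7 this would deliver the opposite configuration at C8. Fallback under kinetic instead of thermodynamic control: starting from 8, silylation of both the hydroxyl and the carboxyl group (Me3SiCl, Et3N) would give trimethylsilyl (2S)-2-Ar-2-(trimethylsilyloxy)acetate F9. Condensation with 9 under Me3SiOTf catalysis in CH2Cl2 at −78 °C is expected to close the ring with high cis selectivity and rejoin the route at 10.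

## Further compounds

F1 | step 7 | (2S,5R)-5-[(benzyloxy)methyl]-2-tert-butyl-5-[2-methoxy-4-methyl-5-(triisopropylsilyloxy)phenyl]-1,3-dioxolan-4-one | CC(C)(C)[C@@H]1OC(=O)[C@](COCc2ccccc2)(c2cc(O[Si](C(C)C)(C(C)C)C(C)C)c(C)cc2OC)O1
F2 | step 9 | (2S,5R)-2-tert-butyl-5-{[(2-methoxypropan-2-yl)oxy]methyl}-5-[2-methoxy-4-methyl-5-(triisopropylsilyloxy)phenyl]-1,3-dioxolan-4-one | CC(C)(C)[C@@H]1OC(=O)[C@](COC(C)(C)OC)(c2cc(O[Si](C(C)C)(C(C)C)C(C)C)c(C)cc2OC)O1
F3 | step 9 | (2S)-3-[(2-methoxypropan-2-yl)oxy]-2-[2-methoxy-4-methyl-5-(triisopropylsilyloxy)phenyl]propane-1,2-diol | OC[C@](O)(COC(C)(C)OC)c1cc(O[Si](C(C)C)(C(C)C)C(C)C)c(C)cc1OC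
F4 | step 9 | (2R)-2-hydroxy-3-[(2-methoxypropan-2-yl)oxy]-2-[2-methoxy-4-methyl-5-(triisopropylsilyloxy)phenyl]propyl (2E)-2-methylbut-2-enoate | C/C=C(\C)C(=O)OC[C@](O)(COC(C)(C)OC)c1cc(O[Si](C(C)C)(C(C)C)C(C)C)c(C)cc1OC
F5 | step 11 | (2R)-2,3-dihydroxy-2-(5-hydroxy-2-methoxy-4-methylphenyl)propyl (2E)-2-methylbut-2-enoate | C/C=C(\C)C(=O)OC[C@](O)(CO)c1cc(O)c(C)cc1OC
F6 | step 11 | (2R)-3-acetoxy-2-(5-acetoxy-2-methoxy-4-methylphenyl)-2-hydroxypropyl (2E)-2-methylbut-2-enoate | C/C=C(\C)C(=O)OC[C@](O)(COC(C)=O)c1cc(OC(C)=O)c(C)cc1OC
F7 | step 5 | benzyl 2-[2-methoxy-4-methyl-5-(triisopropylsilyloxy)phenyl]-2-oxoacetate | O=C(OCc1ccccc1)C(=O)c1cc(O[Si](C(C)C)(C(C)C)C(C)C)c(C)cc1OC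
F8 | step 5 | benzyl (2S)-2-hydroxy-2-[2-methoxy-4-methyl-5-(triisopropylsilyloxy)phenyl]acetate | O=C(OCc1ccccc1)[C@@H](O)c1cc(O[Si](C(C)C)(C(C)C)C(C)C)c(C)cc1OC
F9 | step 6 | trimethylsilyl (2S)-2-[2-methoxy-4-methyl-5-(triisopropylsilyloxy)phenyl]-2-(trimethylsilyloxy)acetate | C[Si](C)(C)OC(=O)[C@@H](O[Si](C)(C)C)c1cc(O[Si](C(C)C)(C(C)C)C(C)C)c(C)cc1OC
A1 | alternative 1 | (2R)-3-acetoxy-2-hydroxy-2-[2-methoxy-4-methyl-5-(triisopropylsilyloxy)phenyl]propyl (2E)-2-methylbut-2-enoate (identical with 19) | C/C=C(\C)C(=O)OC[C@](O)(COC(C)=O)c1cc(O[Si](C(C)C)(C(C)C)C(C)C)c(C)cc1OC
A2 | alternative 1 | {(2R)-2-[2-methoxy-4-methyl-5-(triisopropylsilyloxy)phenyl]oxiran-2-yl}methyl (2E)-2-methylbut-2-enoate | C/C=C(\C)C(=O)OC[C@]1(CO1)c2cc(O[Si](C(C)C)(C(C)C)C(C)C)c(C)cc2OC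
A3 | alternative 1 | 2-[2-methoxy-4-methyl-5-(triisopropylsilyloxy)phenyl]prop-2-en-1-ol | C=C(CO)c1cc(O[Si](C(C)C)(C(C)C)C(C)C)c(C)cc1OC
A4 | alternative 2 | (2R,3E)-1-(tert-butyldimethylsilyloxy)-2-[2-methoxy-4-methyl-5-(triisopropylsilyloxy)phenyl]pent-3-en-2-ol | C/C=C/[C@](O)(CO[Si](C)(C)C(C)(C)C)c1cc(O[Si](C(C)C)(C(C)C)C(C)C)c(C)cc1OC
A5 | alternative 2 | tert-butyldimethyl{[(2Z,4R)-2-[2-methoxy-4-methyl-5-(triisopropylsilyloxy)phenyl]-4-(phenylsulfinyl)pent-2-en-1-yl]oxy}silane (either configuration at sulfur) | C[C@@H](S(=O)c1ccccc1)/C=C(\CO[Si](C)(C)C(C)(C)C)c1cc(O[Si](C(C)C)(C(C)C)C(C)C)c(C)cc1OC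
A6 | alternative 3 | methyl (2R)-3-(tert-butyldimethylsilyloxy)-2-hydroxy-2-[2-methoxy-4-methyl-5-(triisopropylsilyloxy)phenyl]propanoate | COC(=O)[C@](O)(CO[Si](C)(C)C(C)(C)C)c1cc(O[Si](C(C)C)(C(C)C)C(C)C)c(C)cc1OC
A7 | alternative 3 | [2-methoxy-4-methyl-5-(triisopropylsilyloxy)phenyl]boronic acid | COc1cc(C)c(O[Si](C(C)C)(C(C)C)C(C)C)cc1B(O)O
A8 | alternative 3 | methyl 3-(tert-butyldimethylsilyloxy)-2-oxopropanoate | COC(=O)C(=O)CO[Si](C)(C)C(C)(C)C
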